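## Analysis of the target

Compound 26 (propolis-benzofuran A) is a 3,4-dihydro-2H-pyran, numbered here O1, C2, C3, C4, C5, C6. C2 carries a 4-hydroxy-3-methoxyphenyl group, C3 an acetoxymethyl group, C4 is a plain methylene, and C5=C6 is an enol ether whose C5 is bonded to C2 of a 6-acetyl-5-hydroxybenzofuran. There are two stereocentres, C2 (R) and C3 (S); they are adjacent and trans, so both substituents can lie pseudo-equatorial on the half-chair. The sensitive groups are the enol ether (protonation at C5), the C2–O1 bond (a benzylic ether activated by a para oxygen), the primary acetate (base) and the aryl methyl ketone (enolisable, reducible). Three hydroxyls must end differently: the aliphatic one as acetate and two phenols free, one of them hydrogen-bonded to the ketone. The difficulty is to set the trans C2/C3 pair in the absolute sense on a ring that has no other stereocentre, and to bring the enol ether through the deprotections. The plan rests on one feature: O1–C2(aryl)–C3 together with the C5=C6 enol ether is a 2-aryl-2,3-dihydro-4H-pyran-4-one that lacks only its C4 carbonyl oxygen, and that ring is the adduct of an aryl aldehyde (C2, O1) with a 1-methoxy-3-silyloxy diene (C3 to C6).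

## Retrosynthetic reasoning

**26 from 25.** The last bonds cut are the two aryl O–Si bonds. Buffered fluoride is the one deprotection that is neutral towards both the enol ether and the acetate, so the phenols stay silylated to the end.

**25 from 24.** The enol ether is not carried through the synthesis. It is made from its allyl ether isomer 24 (alkene at C4=C5, C6 as OCH2) by moving the double bond one position. Removing the C4 oxygen by hydride passes through an allyl cation stabilised by O1, and that cation takes hydride at C6, so the alkene first lands at C4=C5. The gain is that the acid-labile enol ether appears only after every acidic operation is over.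

**24 from 23 from 22.** The acetate comes from primary alcohol 23. One acid treatment of 22 removes the dioxolane and the alkyl silyl ether but leaves the two aryl silyl ethers. This separates the aliphatic hydroxyl from the phenols by protecting-group class, so no selective acylation is needed, and the allyl ether stage is the window in which acid is tolerated.

**22 from 21 from 20.** The C4–O bond is cut: 22 from allylic alcohol 21 by ionic reduction, 21 from ketone 20 by 1,2-reduction. The forward steps must reduce a vinylogous ester carbonyl while an aryl methyl ketone is present, which is why that ketone is a dioxolane from 11 to 22.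

**20 from 16 and 18 (key disconnection).** C2–C3 and O1–C6 are cut. This divides the molecule into an aldehyde and a diene of similar size; both stereocentres lie on the carbon–carbon bond that is formed; the aldehyde cannot enolise; and the diene already holds the benzofuran on C5 and the oxygenated methylene on C3. The forward reaction must choose one face of the aldehyde, give the anti relation between C2 and C3, and close the ring with loss of the methoxy group.

**16 from 15 from 13.** The O–Si bond of the enol silane is cut, then the one-carbon unit C6: formylation at the heterobenzylic carbon of ketone 13 and O-methylation. The heterobenzylic position is the more acidic of the two α-positions, so the one-carbon unit goes where C5 needs it.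

**13 from 12 from 11 from 9.** These are functional-group changes. The side-chain ketone is unveiled last, because ketalisation could not tell two ketones apart; the phenol is silylated after ketalisation, when it is no longer tied to the carbonyl by a hydrogen bond.

**9 from 3 and 7.** The furan ring of the benzofuran is cut at the aryl–alkyne bond and at O–C2. The forward reaction is a cross-coupling at the C–Br bond followed by attack of the neighbouring phenol on the alkyne. Only the phenol ortho to bromine can reach the alkyne, so the two hydroxyls of 3 need no differentiation.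

**3 from 2 from 1; 7 from 5 and 6, 5 from 4; 18 from 17.** Acylation para to bromine fixes the 1,2,4,5 pattern of the arene, and ether cleavage frees both phenols. The alkyne comes from an aldehyde and a propargyl unit; its carbinol centre is racemic and is erased at 13. The aldehyde partner is the silyl ether of 17.

## Alternatives that were turned down

**Alternative 1:** lactone alkylation on a cyclic sulfate.
- Disconnection: the C4–C5 bond, with C6 carried as a lactone carbonyl. Precursor A1 is an ester of the (R) benzylic carbinol with the benzofuranylacetyl unit; the neighbouring carbon carries a 1,3-diol locked as a cyclic sulfate.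
- Forward key step: a sodium amide base forms the ester enolate, which attacks one of the two diastereotopic CH2–O carbons (6-exo-tet). This closes the δ-lactone and leaves the other arm as a sulfate monoester, A2.
- For: C4 is born as a methylene, so no ring oxygen has to be removed. The enol ether would come from the lactone by reduction and dehydration, where only C5 can lose a proton. On both points this plan is stronger than the chosen one, which pays with a deoxygenation and an alkene shift. Only one stereocentre has to be made beforehand.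
- Against: C3 is set by a choice between two arms that differ only through the neighbouring carbinol centre, so the trans preference is expected but may be modest. The benzylic acyloxy group of A1 is itself a leaving group next to an electron-rich arene and invites elimination under the base. The aryl methyl ketone, written free in A1 and A2, would be enolised by the base and reduced together with the lactone, so it needs the same masking as here. The sulfate monoester needs acid hydrolysis before acetylation. The enantiopure carbinol of A1 needs its own sequence, which brings the length to about that of the chosen route.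
- Comparison: the chosen strategy makes both stereocentres and the ring in one catalytic step from two fragments prepared by routine chemistry, with no diastereotopic-group problem.

**Alternative 2:** late benzofuran by intramolecular Wittig reaction.
- Disconnection: the furan ring of the benzofuran at its C2=C3 bond. Precursor A3 is an ortho-acyloxybenzyl phosphonium salt whose acyl group is the complete dihydropyran.
- Forward key step: a tertiary amine forms the benzylic ylide, which adds to the neighbouring ester carbonyl; loss of the phosphine oxide closes the furan and gives A4, the target silylated at the guaiacyl phenol.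
- For: the heteroarene is built last under mild base. The enol ether travels as a vinylogous carbonate, far less acid-labile than the aryl-conjugated enol ether of 25, and one fluoride step ends the synthesis. In protecting-group economy and in the handling of the enol ether this plan is stronger.
- Against: the key step makes neither the pyran ring nor a stereocentre. The trans (2R,3S) acyl part of A3 must come from a second asymmetric sequence, so the real difficulty is only moved. The carbonyl that the ylide must attack is a vinylogous carbonate and a poor electrophile, and the ylide is weakened by the para acetyl group. The arene of A3 needs four different substituents in a fixed pattern, with the acyl group on one specific oxygen of a 1,4-dioxygenated ring, and the acetyl group offers the ylide a second carbonyl.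
- Comparison: the chosen strategy builds the benzofuran early by a robust alkyne annulation and spends its key step on the hard part, the ring with its two stereocentres.

**Alternative 3:** hydroformylation and lactol formation.
- Disconnection: C5–C6 and O1–C6, with C6 taken from synthesis gas. Precursor A5 is a homoallylic alcohol with the anti carbinol/acetoxymethyl pair in place and an (E) alkene joining C4 and C5 to the benzofuran.
- Forward key step: a rhodium–phosphite catalyst under synthesis gas adds hydrogen to C4 and a formyl group to the heterobenzylic C5. The C2 hydroxyl adds to the new aldehyde and gives lactol A6, which needs only dehydration.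
- For: C4 and C6 arrive at the right oxidation level, nothing is deoxygenated, dehydration of A6 can place the alkene only at C5=C6, and A5 and A6 carry free phenols. In redox economy and in the number of steps after the key step this plan is clearly stronger.
- Against: hydroformylation of a 1,2-disubstituted alkene is slow. The preference for the benzylic carbon that holds for terminal vinylarenes weakens when the other alkene carbon is substituted, so formylation at C4, hydrogenation and alkene migration compete. The furan double bond of the benzofuran is a second alkene. The two stereocentres that matter are again not made in the key step, so A5 needs its own asymmetric, anti-selective bond formation. The closing dehydration would be run on a lactol with two free phenols and an acid-sensitive benzylic ether.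
- Comparison: the chosen strategy is longer after the key step, but its key step has close precedent for every bond it forms and sets the stereocentres itself.

Key step: step 12

Abbreviations: TBS = tert-butyldimethylsilyl (TBSO = its ether oxygen), TMS = trimethylsilyl (TMSO likewise).

Assumption: the (R) ligand is taken to leave the Re face of aldehyde 18 open, as this class of titanium–binaphthol catalyst is expected to do with aryl aldehydes; if the sense is the opposite, the (S) ligand is used and nothing else changes.

## Route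

Step 1
Reactants: 1 2-bromo-1,4-dimethoxybenzene
Product: 2 1-(4-bromo-2,5-dimethoxyphenyl)ethanone
Conditions: AcCl, AlCl3, CH2Cl2, 0 °C
Reagents that add atoms: acetyl chloride, CC(=O)Cl
Why: Friedel–Crafts acylation; the carbon para to bromine and ortho to a methoxy group is the most activated unhindered position, which fixes the 1,2,4,5 pattern. Any cleavage of the ether next to the new ketone by AlCl3 is harmless because step 2 removes both methyl groups.

Step 2
Reactants: 2 bromo dimethoxy ketone
Product: 3 1-(4-bromo-2,5-dihydroxyphenyl)ethanone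
Conditions: BBr3, CH2Cl2, −78 °C to rt; then H2O
Reagents that add atoms: none
Why: Lewis-acid cleavage of aryl methyl ethers through aryloxyboron bromides that hydrolyse on work-up; the aryl bromide and the ketone are inert.

Step 3
Reactants: 4 3-(tert-butyldimethylsilyloxy)propan-1-ol
Product: 5 3-(tert-butyldimethylsilyloxy)propanal
Conditions: TEMPO (cat.), PhI(OAc)2, CH2Cl2, rt
Reagents that add atoms: none
Why: Oxoammonium (TEMPO) oxidation of a primary alcohol, which stops at the aldehyde and leaves the silyl ether alone; 5 is used crude because β-silyloxy aldehydes eliminate on storage.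

Step 4
Reactants: 5 silyloxy aldehyde; 6 propargyl bromide (3-bromoprop-1-yne)
Product: 7 rac-1-(tert-butyldimethylsilyloxy)hex-5-yn-3-ol
Conditions: Zn, THF/sat. aq. NH4Cl, 0 °C to rt
Reagents that add atoms: none
Why: Barbier propargylation; the allenylzinc species adds through its γ-carbon and so should give the homopropargylic alcohol. The carbinol centre is racemic and is erased in step 8.

Step 5
Reactants: 3 bromo dihydroxy ketone; 7 homopropargylic alcohol
Product: 9 1-[2-(4-(TBSO)-2-hydroxybutyl)-5-hydroxy-1-benzofuran-6-yl]ethanone (racemic), via alkynylphenol 8 (not isolated)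
Conditions: PdCl2(PPh3)2 (5 mol %), CuI (10 mol %), Et3N, DMF, 80 °C, argon
Reagents that add atoms: none
Why: Sonogashira coupling at a C–Br bond activated by the para acetyl group, then copper-assisted 5-endo-dig attack of the adjacent phenoxide on the alkyne, which closes the furan. The other phenol is meta to the alkyne and cannot reach it.

Step 6
Reactants: 9 benzofuran keto diol
Product: 11 2-[4-(TBSO)-2-hydroxybutyl]-6-(2-methyl-1,3-dioxolan-2-yl)-1-benzofuran-5-ol (racemic), via bis-TMS ether 10 (not isolated)
Conditions: Me3SiOCH2CH2OSiMe3 (4 equiv), Me3SiOTf (cat.), CH2Cl2, −20 °C to rt; pyridine; then K2CO3, MeOH, 0 °C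
Reagents that add atoms: 1,2-bis(trimethylsilyloxy)ethane, C[Si](C)(C)OCCO[Si](C)(C)C
Why: Silyl-triflate-catalysed ketalisation with the bis-silyl glycol; phenol and carbinol are capped as TMS ethers in the flask, which breaks the phenol–carbonyl hydrogen bond, and siloxane formation drives the reaction. Brief methanolysis then removes only the two TMS groups and leaves the dioxolane and the primary TBS ether.

Step 7
Reactants: 11 ketal phenol
Product: 12 4-(TBSO)-1-[5-(TBSO)-6-(2-methyl-1,3-dioxolan-2-yl)-1-benzofuran-2-yl]butan-2-ol (racemic)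
Conditions: TBSCl (1.05 equiv), imidazole, CH2Cl2, 0 °C
Reagents that add atoms: tert-butyldimethylsilyl chloride, CC(C)(C)[Si](C)(C)Cl
Why: Silylation; with one equivalent of reagent the phenol should react far faster than the secondary carbinol.

Step 8
Reactants: 12 secondary alcohol
Product: 13 4-(TBSO)-1-[5-(TBSO)-6-(2-methyl-1,3-dioxolan-2-yl)-1-benzofuran-2-yl]butan-2-one
Conditions: Dess–Martin periodinane, NaHCO3, CH2Cl2, 0 °C to rt
Reagents that add atoms: none
Why: Dess–Martin oxidation under buffered conditions, so that the dioxolane and silyl ethers survive; the phenol is protected and cannot be oxidised.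

Step 9
Reactants: 13 benzofuranylmethyl ketone
Product: 15 (E)-5-(TBSO)-1-methoxy-2-[5-(TBSO)-6-(2-methyl-1,3-dioxolan-2-yl)-1-benzofuran-2-yl]pent-1-en-3-one, via lithium enolate 14 (not isolated)
Conditions: LiN(SiMe3)2 (1.1 equiv), THF, −78 °C; HCO2CH2CF3; then Me2SO4, DMPU, −78 °C to rt
Reagents that add atoms: 2,2,2-trifluoroethyl formate, O=COCC(F)(F)F; dimethyl sulfate, COS(=O)(=O)OC
Why: Crossed Claisen formylation at the more acidic heterobenzylic CH2 (its enolate is conjugated with the benzofuran), then O-methylation of the β-ketoaldehyde enolate at the less hindered formyl oxygen. The low temperature and the weakly nucleophilic trifluoroethoxide protect the β-silyloxy ketone and the aryl silyl ether; the alkene geometry of 15 has no consequence later.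

Step 10
Reactants: 15 methoxymethylene ketone
Product: 16 (1E,3Z)-5-(TBSO)-1-methoxy-2-[5-(TBSO)-6-(2-methyl-1,3-dioxolan-2-yl)-1-benzofuran-2-yl]-3-(TMSO)penta-1,3-diene
Conditions: LiN(SiMe3)2, THF, −78 °C; Me3SiCl, Et3N, −78 to 0 °C; pentane, filtration
Reagents that add atoms: chlorotrimethylsilane, C[Si](C)(C)Cl
Why: Kinetic enolisation at the only remaining α-CH2 and O-silylation; the branched acyl substituent favours the (Z) enolate, and a β-silyloxy lithium enolate does not eliminate at −78 °C. Diene 16 is moisture-sensitive and is used without chromatography.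

Step 11
Reactants: 17 vanillin (4-hydroxy-3-methoxybenzaldehyde)
Product: 18 4-(tert-butyldimethylsilyloxy)-3-methoxybenzaldehyde
Conditions: TBSCl, imidazole, DMF, rt
Reagents that add atoms: tert-butyldimethylsilyl chloride, CC(C)(C)[Si](C)(C)Cl
Why: Routine phenol silylation; it removes the acidic proton that would destroy the titanium catalyst and the diene.

Step 12
Reactants: 16 siloxy diene (1.5 equiv); 18 silylated vanillin
Product: 20 (2R,3S)-2-[4-(TBSO)-3-methoxyphenyl]-3-[(TBSO)methyl]-5-[5-(TBSO)-6-(2-methyl-1,3-dioxolan-2-yl)-1-benzofuran-2-yl]-2,3-dihydro-4H-pyran-4-one, via aldol adduct 19 (not isolated)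
Conditions: (R)-1,1'-bi-2-naphthol (20 mol %), Ti(OiPr)4 (10 mol %), 4 Å molecular sieves, Et2O, −20 °C; then CF3CO2H (2 equiv), CH2Cl2, 0 °C; NaHCO3
Reagents that add atoms: none
Why: The binaphthol–titanium Lewis acid (tetravalent titanium) binds the aldehyde oxygen of 18, and the enol-silane terminus of 16 adds to the carbonyl carbon in a Mukaiyama aldol step with silyl transfer to give 19; CF3CO2H then lets the silyloxy oxygen add to the methoxy-bearing carbon and expel the methoxy group as MeOSiMe3. The closest known reaction type is the Lewis-acid-catalysed enantioselective hetero-Diels–Alder (aldol–cyclisation) of 1-methoxy-3-silyloxy dienes with aryl aldehydes to 2-aryl-2,3-dihydro-4H-pyran-4-ones. The one ring closes by 6-endo-trig oxa-conjugate addition followed by β-elimination, favoured because the acceptor is a vinylogous ester and the product is the conjugated pyranone. C2 is set by the chiral ligand, which leaves the Re face of the aldehyde open, so the new C2–C3 bond should give the (R) carbinol carbon. C3 is set relative to C2 in an open antiperiplanar transition state: the aldehyde aryl group turns away from the branched, benzofuran-bearing substituent on the enol-silane carbon and so lies next to CH2OTBS, which gives the anti adduct and hence the 2,3-trans ring. The step needs site selectivity (only the silyl enol ether terminus of 16 is nucleophilic), face selectivity at the aldehyde (ligand) and anti simple diastereoselection (open transition state with the (Z) enol silane). The aldehyde cannot enolise, and the dioxolane keeps the aryl ketone out of the aldol manifold.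

Step 13
Reactants: 20 dihydropyranone
Product: 21 (2R,3R,4R)-2-[4-(TBSO)-3-methoxyphenyl]-3-[(TBSO)methyl]-5-[5-(TBSO)-6-(2-methyl-1,3-dioxolan-2-yl)-1-benzofuran-2-yl]-3,4-dihydro-2H-pyran-4-ol
Conditions: NaBH4, CeCl3·7H2O, MeOH/CH2Cl2, −78 to −40 °C
Reagents that add atoms: none
Why: Luche 1,2-reduction of the vinylogous ester; CeCl3 activates the carbonyl and suppresses conjugate reduction. Axial hydride delivery should give the alcohol trans to the C3 substituent, but the C4 configuration is lost in step 14; 21 is used without acidic chromatography.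

Step 14
Reactants: 21 allylic alcohol
Product: 22 (2R,3S)-2-[4-(TBSO)-3-methoxyphenyl]-3-[(TBSO)methyl]-5-[5-(TBSO)-6-(2-methyl-1,3-dioxolan-2-yl)-1-benzofuran-2-yl]-3,6-dihydro-2H-pyran
Conditions: Et3SiH (5 equiv), BF3·OEt2 (0.5 equiv), CH2Cl2, −78 °C
Reagents that add atoms: none
Why: Ferrier-type reductive rearrangement; the Lewis acid ionises the allylic C4–OH to the allyl cation stabilised by O1, and the silane delivers hydride to the oxocarbenium carbon C6, which moves the alkene to C4=C5. C2 and C3 are not touched; the low temperature and the substoichiometric Lewis acid should spare the dioxolane.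

Step 15
Reactants: 22 allyl ether
Product: 23 (2R,3S)-5-[6-acetyl-5-(TBSO)-1-benzofuran-2-yl]-3-(hydroxymethyl)-2-[4-(TBSO)-3-methoxyphenyl]-3,6-dihydro-2H-pyran
Conditions: TsOH·H2O (0.2 equiv), THF/H2O 4:1, rt
Reagents that add atoms: water, O
Why: Acid hydrolysis; the dioxolane and the primary alkyl silyl ether are cleaved, whereas aryl silyl ethers are much slower in acid. The step is placed here because the allyl ether tolerates dilute acid and the later enol ether would not.

Step 16
Reactants: 23 primary alcohol
Product: 24 (2R,3S)-3-(acetoxymethyl)-5-[6-acetyl-5-(TBSO)-1-benzofuran-2-yl]-2-[4-(TBSO)-3-methoxyphenyl]-3,6-dihydro-2H-pyran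
Conditions: Ac2O, pyridine, DMAP (cat.), CH2Cl2, 0 °C
Reagents that add atoms: acetic anhydride, CC(=O)OC(C)=O
Why: Acylation of the only free hydroxyl; should the silyl group next to the acetyl have been lost in step 15, the hydrogen-bonded phenol would still not be acylated under these conditions.

Step 17
Reactants: 24 allyl ether acetate
Product: 25 (2R,3S)-3-(acetoxymethyl)-5-[6-acetyl-5-(TBSO)-1-benzofuran-2-yl]-2-[4-(TBSO)-3-methoxyphenyl]-3,4-dihydro-2H-pyran
Conditions: RuHCl(CO)(PPh3)3 (5 mol %), toluene, 80 °C
Reagents that add atoms: none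
Why: Metal-hydride isomerisation of an allyl ether to an enol ether (hydrometalation, then β-hydride elimination from the C6–H next to oxygen), driven by conjugation of the new alkene with O1 and the benzofuran. The conditions are neutral, so acetate, ketone and silyl ethers persist, and C2 and C3 are not part of the allyl system that is moved.

Step 18
Reactants: 25 bis-silyl ether
Product: 26 propolis-benzofuran A, (2R,3S)-3-(acetoxymethyl)-5-(6-acetyl-5-hydroxy-1-benzofuran-2-yl)-2-(4-hydroxy-3-methoxyphenyl)-3,4-dihydro-2H-pyran
Conditions: Bu4NF, AcOH (1:1), THF, 0 °C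
Reagents that add atoms: none
Why: Fluoride cleavage of the two aryl silyl ethers; buffering with AcOH protects the acetate from phenoxide and basic fluoride, and the medium is too weakly acidic to protonate the aryl-conjugated enol ether.

## Compound list

1 | 2-bromo-1,4-dimethoxybenzene | COc1ccc(OC)c(Br)c1 | starting material
2 | 1-(4-bromo-2,5-dimethoxyphenyl)ethanone | CC(=O)c1cc(OC)c(Br)cc1OC | intermediate
3 | 1-(4-bromo-2,5-dihydroxyphenyl)ethanone | CC(=O)c1cc(O)c(Br)cc1O | intermediate
4 | 3-(tert-butyldimethylsilyloxy)propan-1-ol | CC(C)(C)[Si](C)(C)OCCCO | starting material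
5 | 3-(tert-butyldimethylsilyloxy)propanal | CC(C)(C)[Si](C)(C)OCCC=O | intermediate
6 | propargyl bromide (3-bromoprop-1-yne) | C#CCBr | starting material
7 | rac-1-(tert-butyldimethylsilyloxy)hex-5-yn-3-ol | CC(C)(C)[Si](C)(C)OCCC(O)CC#C | intermediate
8 | 1-[4-(6-(TBSO)-4-hydroxyhex-1-yn-1-yl)-2,5-dihydroxyphenyl]ethanone (racemic, not isolated) | CC(=O)c1cc(O)c(C#CCC(O)CCO[Si](C)(C)C(C)(C)C)cc1O | intermediate
9 | 1-[2-(4-(TBSO)-2-hydroxybutyl)-5-hydroxy-1-benzofuran-6-yl]ethanone (racemic) | CC(=O)c1cc2oc(CC(O)CCO[Si](C)(C)C(C)(C)C)cc2cc1O | intermediate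
10 | 2-methyl-2-[2-(4-(TBSO)-2-(TMSO)butyl)-5-(TMSO)-1-benzofuran-6-yl]-1,3-dioxolane (racemic, not isolated) | CC1(OCCO1)c1cc2oc(CC(CCO[Si](C)(C)C(C)(C)C)O[Si](C)(C)C)cc2cc1O[Si](C)(C)C | intermediate
11 | 2-[4-(TBSO)-2-hydroxybutyl]-6-(2-methyl-1,3-dioxolan-2-yl)-1-benzofuran-5-ol (racemic) | CC1(OCCO1)c1cc2oc(CC(O)CCO[Si](C)(C)C(C)(C)C)cc2cc1O | intermediate
12 | 4-(TBSO)-1-[5-(TBSO)-6-(2-methyl-1,3-dioxolan-2-yl)-1-benzofuran-2-yl]butan-2-ol (racemic) | CC1(OCCO1)c1cc2oc(CC(O)CCO[Si](C)(C)C(C)(C)C)cc2cc1O[Si](C)(C)C(C)(C)C | intermediate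
13 | 4-(TBSO)-1-[5-(TBSO)-6-(2-methyl-1,3-dioxolan-2-yl)-1-benzofuran-2-yl]butan-2-one | CC1(OCCO1)c1cc2oc(CC(=O)CCO[Si](C)(C)C(C)(C)C)cc2cc1O[Si](C)(C)C(C)(C)C | intermediate
14 | lithium 5-(TBSO)-2-[5-(TBSO)-6-(2-methyl-1,3-dioxolan-2-yl)-1-benzofuran-2-yl]-3-oxopent-1-en-1-olate (not isolated) | [Li+].[O-]C=C(C(=O)CCO[Si](C)(C)C(C)(C)C)c1cc2cc(O[Si](C)(C)C(C)(C)C)c(C3(C)OCCO3)cc2o1 | intermediate
15 | (E)-5-(TBSO)-1-methoxy-2-[5-(TBSO)-6-(2-methyl-1,3-dioxolan-2-yl)-1-benzofuran-2-yl]pent-1-en-3-one | CO/C=C(\c1cc2cc(O[Si](C)(C)C(C)(C)C)c(C3(C)OCCO3)cc2o1)C(=O)CCO[Si](C)(C)C(C)(C)C | intermediate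
16 | (1E,3Z)-5-(TBSO)-1-methoxy-2-[5-(TBSO)-6-(2-methyl-1,3-dioxolan-2-yl)-1-benzofuran-2-yl]-3-(TMSO)penta-1,3-diene | CO/C=C(\c1cc2cc(O[Si](C)(C)C(C)(C)C)c(C3(C)OCCO3)cc2o1)/C(O[Si](C)(C)C)=C/CO[Si](C)(C)C(C)(C)C | intermediate
17 | vanillin (4-hydroxy-3-methoxybenzaldehyde) | COc1cc(C=O)ccc1O | starting material
18 | 4-(tert-butyldimethylsilyloxy)-3-methoxybenzaldehyde | COc1cc(C=O)ccc1O[Si](C)(C)C(C)(C)C | intermediate
19 | (1E,4S,5R)-5-[4-(TBSO)-3-methoxyphenyl]-4-[(TBSO)methyl]-1-methoxy-2-[5-(TBSO)-6-(2-methyl-1,3-dioxolan-2-yl)-1-benzofuran-2-yl]-5-(TMSO)pent-1-en-3-one (anti aldol adduct, not isolated) | COc1cc([C@H](O[Si](C)(C)C)[C@H](CO[Si](C)(C)C(C)(C)C)C(=O)/C(=C/OC)c2cc3cc(O[Si](C)(C)C(C)(C)C)c(C4(C)OCCO4)cc3o2)ccc1O[Si](C)(C)C(C)(C)C | intermediate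
20 | (2R,3S)-2-[4-(TBSO)-3-methoxyphenyl]-3-[(TBSO)methyl]-5-[5-(TBSO)-6-(2-methyl-1,3-dioxolan-2-yl)-1-benzofuran-2-yl]-2,3-dihydro-4H-pyran-4-one | COc1cc([C@@H]2OC=C(c3cc4cc(O[Si](C)(C)C(C)(C)C)c(C5(C)OCCO5)cc4o3)C(=O)[C@H]2CO[Si](C)(C)C(C)(C)C)ccc1O[Si](C)(C)C(C)(C)C | intermediate
21 | (2R,3R,4R)-2-[4-(TBSO)-3-methoxyphenyl]-3-[(TBSO)methyl]-5-[5-(TBSO)-6-(2-methyl-1,3-dioxolan-2-yl)-1-benzofuran-2-yl]-3,4-dihydro-2H-pyran-4-ol (expected major C4 epimer) | COc1cc([C@@H]2OC=C(c3cc4cc(O[Si](C)(C)C(C)(C)C)c(C5(C)OCCO5)cc4o3)[C@H](O)[C@H]2CO[Si](C)(C)C(C)(C)C)ccc1O[Si](C)(C)C(C)(C)C | intermediate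
22 | (2R,3S)-2-[4-(TBSO)-3-methoxyphenyl]-3-[(TBSO)methyl]-5-[5-(TBSO)-6-(2-methyl-1,3-dioxolan-2-yl)-1-benzofuran-2-yl]-3,6-dihydro-2H-pyran | COc1cc([C@@H]2OCC(c3cc4cc(O[Si](C)(C)C(C)(C)C)c(C5(C)OCCO5)cc4o3)=C[C@H]2CO[Si](C)(C)C(C)(C)C)ccc1O[Si](C)(C)C(C)(C)C | intermediate
23 | (2R,3S)-5-[6-acetyl-5-(TBSO)-1-benzofuran-2-yl]-3-(hydroxymethyl)-2-[4-(TBSO)-3-methoxyphenyl]-3,6-dihydro-2H-pyran | COc1cc([C@@H]2OCC(c3cc4cc(O[Si](C)(C)C(C)(C)C)c(C(C)=O)cc4o3)=C[C@H]2CO)ccc1O[Si](C)(C)C(C)(C)C | intermediate
24 | (2R,3S)-3-(acetoxymethyl)-5-[6-acetyl-5-(TBSO)-1-benzofuran-2-yl]-2-[4-(TBSO)-3-methoxyphenyl]-3,6-dihydro-2H-pyran | COc1cc([C@@H]2OCC(c3cc4cc(O[Si](C)(C)C(C)(C)C)c(C(C)=O)cc4o3)=C[C@H]2COC(C)=O)ccc1O[Si](C)(C)C(C)(C)C | intermediate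
25 | (2R,3S)-3-(acetoxymethyl)-5-[6-acetyl-5-(TBSO)-1-benzofuran-2-yl]-2-[4-(TBSO)-3-methoxyphenyl]-3,4-dihydro-2H-pyran | COc1cc([C@@H]2OC=C(c3cc4cc(O[Si](C)(C)C(C)(C)C)c(C(C)=O)cc4o3)C[C@H]2COC(C)=O)ccc1O[Si](C)(C)C(C)(C)C | intermediate
26 | propolis-benzofuran A, (2R,3S)-3-(acetoxymethyl)-5-(6-acetyl-5-hydroxy-1-benzofuran-2-yl)-2-(4-hydroxy-3-methoxyphenyl)-3,4-dihydro-2H-pyran | COc1cc([C@@H]2OC=C(c3cc4cc(O)c(C(C)=O)cc4o3)C[C@H]2COC(C)=O)ccc1O | target

## Step count and least certain steps

Total: 18 steps. Longest linear sequence: 15 steps (1, 2, 5 to 10, 12 to 18).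

**Step 12 (key step).** The most likely failure is poor simple diastereoselection: the hindered, fully substituted diene may add through a synclinal or concerted arrangement and give the cis ring. Slow addition to the electron-rich aldehyde, with loss of the diene, is the second danger. Equilibration at C3 with base is not relied on as a remedy, because the C3 enolate can expel O1 (ring opening to an enone), which would cost the C2 configuration, and can also lose the silyloxy group.

Fallback: the terminal substituent is taken off the diene, so that only C2 is set in the catalytic step, and C3 is made afterwards by enolate chemistry. The fallback sets out from 3. Coupling with pent-4-yn-2-ol under the conditions of step 5 should give, through alkynylphenol F1, benzofuran diol F2. Ketalisation as in step 6 (through bis-TMS ether F3) gives ketal phenol F4; silylation as in step 7 gives F5; Dess–Martin oxidation gives methyl ketone F6. Formylation and O-methylation as in step 9 (through lithium enolate F7) give methoxymethylene ketone F8, and LiN(SiMe3)2/Me3SiCl gives diene F9, whose nucleophilic terminus is unsubstituted. Under the conditions of step 12, F9 and 18 should give, through aldol adduct F10, pyranone F11 with C2 as its only stereocentre; this is the best-precedented form of the cycloaddition. LiN(iPr)2 at −78 °C then forms the C3 enolate, which is trapped at that temperature with monomeric formaldehyde on the face away from the C2 aryl group to give trans hydroxymethyl pyranone F12. TBSCl/imidazole returns to the route at 20.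

**Step 17.** The most likely failure is slow hydrometalation of the trisubstituted alkene, or migration of the double bond in the other direction (towards C3), which would erase the C3 stereocentre.

Fallback: the alkene is moved by base before any base-sensitive group is present. The fallback sets out from 22. KOtBu in DMSO removes an allylic proton at C6, next to oxygen, and reprotonation at C4 gives the enol ether; the alkoxide also cleaves the two aryl silyl ethers, so the product is bis-phenol enol ether F13. Bu4NF removes the alkyl silyl ether to give ketal triol F14. Pyridinium p-toluenesulfonate in wet acetone removes the dioxolane to give triol F15; the aryl-conjugated enol ether should protonate far more slowly than the ketal ionises. Acetylation with vinyl acetate and Candida antarctica lipase B, which acylates aliphatic but not phenolic hydroxyls, returns to the route at 26.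

**Step 14.** The most likely failure is ionisation of the dioxolane or of the benzylic C2–O1 bond by the Lewis acid, proton loss from the allyl cation to a 2H-pyran, or capture of the cation by unreacted alcohol.

Fallback: the cation is avoided by an alkene-transposing reduction of the enone tosylhydrazone. The fallback sets out from 20, which is condensed with TsNHNH2 in EtOH to give tosylhydrazone F16. Catecholborane in CHCl3 at 0 °C adds hydride to the C=N bond; NaOAc·3H2O and warming then expel the sulfinate and dinitrogen with transfer of hydrogen to C6 and shift of the alkene to C4=C5. This returns to the route at 22 and passes by 21.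

**Step 6.** The most likely failure is incomplete ketalisation of a hindered, electron-rich aryl ketone, or loss of the primary silyl ether to the silyl triflate.

Fallback: the ketone is masked before the phenols are freed. The fallback sets out from 2, which is not hydrogen-bonded and should ketalise under ordinary conditions (ethylene glycol, TsOH, toluene, water removal) to bromo ketal F17. NaSEt in DMF at 120 °C cleaves both methyl ethers without touching the ketal and gives hydroquinone ketal F18. Copper-free coupling with 7 (PdCl2(MeCN)2, 2-dicyclohexylphosphino-2',4',6'-triisopropylbiphenyl, Cs2CO3, MeCN, 80 °C) and cyclisation through alkynylphenol F19 return to the route at 11.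

## Further compounds

F1 | step 12 | 1-[2,5-dihydroxy-4-(4-hydroxypent-1-yn-1-yl)phenyl]ethanone (racemic, not isolated) | CC(=O)c1cc(O)c(C#CCC(C)O)cc1O
F2 | step 12 | 1-[5-hydroxy-2-(2-hydroxypropyl)-1-benzofuran-6-yl]ethanone (racemic) | CC(=O)c1cc2oc(CC(C)O)cc2cc1O
F3 | step 12 | 2-methyl-2-[5-(TMSO)-2-(2-(TMSO)propyl)-1-benzofuran-6-yl]-1,3-dioxolane (racemic, not isolated) | CC(Cc1cc2cc(O[Si](C)(C)C)c(C3(C)OCCO3)cc2o1)O[Si](C)(C)C
F4 | step 12 | 2-(2-hydroxypropyl)-6-(2-methyl-1,3-dioxolan-2-yl)-1-benzofuran-5-ol (racemic) | CC(O)Cc1cc2cc(O)c(C3(C)OCCO3)cc2o1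
F5 | step 12 | 1-[5-(TBSO)-6-(2-methyl-1,3-dioxolan-2-yl)-1-benzofuran-2-yl]propan-2-ol (racemic) | CC(O)Cc1cc2cc(O[Si](C)(C)C(C)(C)C)c(C3(C)OCCO3)cc2o1
F6 | step 12 | 1-[5-(TBSO)-6-(2-methyl-1,3-dioxolan-2-yl)-1-benzofuran-2-yl]propan-2-one | CC(=O)Cc1cc2cc(O[Si](C)(C)C(C)(C)C)c(C3(C)OCCO3)cc2o1
F7 | step 12 | lithium 2-[5-(TBSO)-6-(2-methyl-1,3-dioxolan-2-yl)-1-benzofuran-2-yl]-3-oxobut-1-en-1-olate (not isolated) | [Li+].[O-]C=C(C(C)=O)c1cc2cc(O[Si](C)(C)C(C)(C)C)c(C3(C)OCCO3)cc2o1
F8 | step 12 | (E)-4-methoxy-3-[5-(TBSO)-6-(2-methyl-1,3-dioxolan-2-yl)-1-benzofuran-2-yl]but-3-en-2-one | CO/C=C(\c1cc2cc(O[Si](C)(C)C(C)(C)C)c(C3(C)OCCO3)cc2o1)C(C)=O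
F9 | step 12 | (E)-1-methoxy-2-[5-(TBSO)-6-(2-methyl-1,3-dioxolan-2-yl)-1-benzofuran-2-yl]-3-(TMSO)buta-1,3-diene | CO/C=C(\c1cc2cc(O[Si](C)(C)C(C)(C)C)c(C3(C)OCCO3)cc2o1)C(=C)O[Si](C)(C)C
F10 | step 12 | (1E,5R)-5-[4-(TBSO)-3-methoxyphenyl]-1-methoxy-2-[5-(TBSO)-6-(2-methyl-1,3-dioxolan-2-yl)-1-benzofuran-2-yl]-5-(TMSO)pent-1-en-3-one (not isolated) | COc1cc([C@@H](CC(=O)/C(=C/OC)c2cc3cc(O[Si](C)(C)C(C)(C)C)c(C4(C)OCCO4)cc3o2)O[Si](C)(C)C)ccc1O[Si](C)(C)C(C)(C)C
F11 | step 12 | (2R)-2-[4-(TBSO)-3-methoxyphenyl]-5-[5-(TBSO)-6-(2-methyl-1,3-dioxolan-2-yl)-1-benzofuran-2-yl]-2,3-dihydro-4H-pyran-4-one | COc1cc([C@@H]2OC=C(c3cc4cc(O[Si](C)(C)C(C)(C)C)c(C5(C)OCCO5)cc4o3)C(=O)C2)ccc1O[Si](C)(C)C(C)(C)C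
F12 | step 12 | (2R,3S)-3-(hydroxymethyl)-2-[4-(TBSO)-3-methoxyphenyl]-5-[5-(TBSO)-6-(2-methyl-1,3-dioxolan-2-yl)-1-benzofuran-2-yl]-2,3-dihydro-4H-pyran-4-one | COc1cc([C@@H]2OC=C(c3cc4cc(O[Si](C)(C)C(C)(C)C)c(C5(C)OCCO5)cc4o3)C(=O)[C@H]2CO)ccc1O[Si](C)(C)C(C)(C)C
F13 | step 17 | (2R,3S)-3-[(TBSO)methyl]-5-[5-hydroxy-6-(2-methyl-1,3-dioxolan-2-yl)-1-benzofuran-2-yl]-2-(4-hydroxy-3-methoxyphenyl)-3,4-dihydro-2H-pyran | COc1cc([C@@H]2OC=C(c3cc4cc(O)c(C5(C)OCCO5)cc4o3)C[C@H]2CO[Si](C)(C)C(C)(C)C)ccc1O
F14 | step 17 | (2R,3S)-3-(hydroxymethyl)-5-[5-hydroxy-6-(2-methyl-1,3-dioxolan-2-yl)-1-benzofuran-2-yl]-2-(4-hydroxy-3-methoxyphenyl)-3,4-dihydro-2H-pyran | COc1cc([C@@H]2OC=C(c3cc4cc(O)c(C5(C)OCCO5)cc4o3)C[C@H]2CO)ccc1O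
F15 | step 17 | (2R,3S)-5-(6-acetyl-5-hydroxy-1-benzofuran-2-yl)-3-(hydroxymethyl)-2-(4-hydroxy-3-methoxyphenyl)-3,4-dihydro-2H-pyran | COc1cc([C@@H]2OC=C(c3cc4cc(O)c(C(C)=O)cc4o3)C[C@H]2CO)ccc1O
F16 | step 14 | N'-[(2R,3S)-2-[4-(TBSO)-3-methoxyphenyl]-3-[(TBSO)methyl]-5-[5-(TBSO)-6-(2-methyl-1,3-dioxolan-2-yl)-1-benzofuran-2-yl]-2,3-dihydro-4H-pyran-4-ylidene]-4-methylbenzenesulfonohydrazide | COc1cc([C@@H]2OC=C(c3cc4cc(O[Si](C)(C)C(C)(C)C)c(C5(C)OCCO5)cc4o3)C(=NNS(=O)(=O)c3ccc(C)cc3)[C@H]2CO[Si](C)(C)C(C)(C)C)ccc1O[Si](C)(C)C(C)(C)C
F17 | step 6 | 2-(4-bromo-2,5-dimethoxyphenyl)-2-methyl-1,3-dioxolane | CC1(OCCO1)c1cc(OC)c(Br)cc1OC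
F18 | step 6 | 2-bromo-5-(2-methyl-1,3-dioxolan-2-yl)benzene-1,4-diol | CC1(OCCO1)c1cc(O)c(Br)cc1O
F19 | step 6 | 2-[6-(TBSO)-4-hydroxyhex-1-yn-1-yl]-5-(2-methyl-1,3-dioxolan-2-yl)benzene-1,4-diol (racemic, not isolated) | CC1(OCCO1)c1cc(O)c(C#CCC(O)CCO[Si](C)(C)C(C)(C)C)cc1O
A1 | alternative 1 | (R)-[4-(TBSO)-3-methoxyphenyl](2,2-dioxo-1,3,2-dioxathian-5-yl)methyl 2-[6-acetyl-5-(TBSO)-1-benzofuran-2-yl]acetate | COc1cc([C@H](OC(=O)Cc2cc3cc(O[Si](C)(C)C(C)(C)C)c(C(C)=O)cc3o2)C2COS(=O)(=O)OC2)ccc1O[Si](C)(C)C(C)(C)C
A2 | alternative 1 | sodium [(2R,3S)-5-[6-acetyl-5-(TBSO)-1-benzofuran-2-yl]-2-[4-(TBSO)-3-methoxyphenyl]-6-oxotetrahydro-2H-pyran-3-yl]methyl sulfate (C5 unassigned) | COc1cc([C@@H]2OC(=O)C(c3cc4cc(O[Si](C)(C)C(C)(C)C)c(C(C)=O)cc4o3)C[C@H]2COS(=O)(=O)[O-])ccc1O[Si](C)(C)C(C)(C)C.[Na+]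
A3 | alternative 2 | {2-[(2R,3S)-3-(acetoxymethyl)-2-(4-(TBSO)-3-methoxyphenyl)-3,4-dihydro-2H-pyran-5-carbonyloxy]-4-acetyl-5-hydroxybenzyl}triphenylphosphonium bromide | COc1cc([C@@H]2OC=C(C(=O)Oc3cc(C(C)=O)c(O)cc3C[P+](c3ccccc3)(c3ccccc3)c3ccccc3)C[C@H]2COC(C)=O)ccc1O[Si](C)(C)C(C)(C)C.[Br-]
A4 | alternative 2 | propolis-benzofuran A silylated (TBS) at the guaiacyl phenol | COc1cc([C@@H]2OC=C(c3cc4cc(O)c(C(C)=O)cc4o3)C[C@H]2COC(C)=O)ccc1O[Si](C)(C)C(C)(C)C
A5 | alternative 3 | (2S,3E)-4-(6-acetyl-5-hydroxy-1-benzofuran-2-yl)-2-[(R)-hydroxy(4-hydroxy-3-methoxyphenyl)methyl]but-3-en-1-yl acetate | COc1cc([C@H](O)[C@H](COC(C)=O)/C=C/c2cc3cc(O)c(C(C)=O)cc3o2)ccc1O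
A6 | alternative 3 | (2R,3S)-3-(acetoxymethyl)-5-(6-acetyl-5-hydroxy-1-benzofuran-2-yl)-2-(4-hydroxy-3-methoxyphenyl)tetrahydro-2H-pyran-6-ol (C5 and C6 unassigned) | COc1cc([C@@H]2OC(O)C(c3cc4cc(O)c(C(C)=O)cc4o3)C[C@H]2COC(C)=O)ccc1O
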